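**Plan**
1. Retrosynthetic cuts, last bond first: the C8–O–SO3H ester and the two benzyl-type ethers; the C3=C4 double bond (back to a C3 dimethyl ketal); N1–C8a (retro-Beckmann, lactam back to a five-membered ketone oxime); the C2 oxygen of the indanone; the CH2–C1' bond of the diarylmethane; the C6–CHO bond.
2. Enabling feature: in the quinolinone ring N1 sits between the C2 carbonyl and C8a, and the neighbouring C8 carries oxygen. This is the array C1(=O)–C7a–C7(O) of a 7-oxyindan-1-one with nitrogen inserted into the C1–C7a bond.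
3. Forward order: the benzene ring and the five-membered ring come with the starting material. The arylmethyl arm is attached at C6, C2 is oxidised and ketalised, and C1 is oximated. The carbocycle is then expanded to the six-membered lactam, and loss of methanol makes it the 2-quinolone.
4. Stereochemistry: the target has no stereocentre. The only stereochemical element of the route is the C=N geometry of oxime 14, set by the peri C7 ether oxygen, and it decides which bond migrates.

Key step: step 8

Remark: the target is achiral (no stereocentre, axis or plane of chirality), so there is no enantiomer to select.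
Remark: the target is drawn as the free hydrogen sulfate. Aryl hydrogen sulfates catalyse their own hydrolysis, so the ester is carried as its sodium salt and protonated only in the last operation.

**Step 1**
Reactants: 1 7-hydroxyindan-1-one; 2 paraformaldehyde
Product: 3 7-hydroxy-1-oxo-2,3-dihydro-1H-indene-6-carbaldehyde
Conditions: MgCl2 (anhydrous), Et3N, (CH2O)n, MeCN, reflux; 1 M HCl work-up
Reagents that add atoms: paraformaldehyde 2, C=O
Why: Casnati–Skattebøl ortho-formylation, in which the magnesium phenoxide binds formaldehyde and delivers it to C6, the only free ortho carbon (the electronically favoured para carbon C4 is out of reach of the chelate), and a second formaldehyde oxidises the resulting magnesium benzyl alkoxide to the aldehyde by hydride transfer.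

**Step 2**
Reactants: 3 7-hydroxy-1-oxo-2,3-dihydro-1H-indene-6-carbaldehyde; 4 4-methoxybenzyl chloride
Product: 5 7-[(4-methoxybenzyl)oxy]-1-oxo-2,3-dihydro-1H-indene-6-carbaldehyde
Conditions: K2CO3, NaI (cat.), DMF, 40 °C
Reagents that add atoms: 4-methoxybenzyl chloride 4, COc1ccc(CCl)cc1
Why: Williamson etherification of an acidic, doubly ortho-acylated phenol under a weak base at low temperature, which should spare the keto aldehyde from Claisen–Schmidt self-condensation; a 4-methoxybenzyl ether is preferred to an allyl ether because it offers no alkene for intramolecular 1,3-dipolar cycloaddition with the diazoalkane of step 3 and can later be removed by acid beside the plain benzyl ether.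

**Step 3**
Reactants: 5 7-[(4-methoxybenzyl)oxy]-1-oxo-2,3-dihydro-1H-indene-6-carbaldehyde; 6 4-(benzyloxy)-3-methoxyphenylboronic acid
Product: 10 6-[4-(benzyloxy)-3-methoxybenzyl]-7-[(4-methoxybenzyl)oxy]indan-1-one, via tosylhydrazone 7 (not isolated), via diazoalkane 8 (not isolated), via benzylic boronic acid 9 (not isolated)
Conditions: TsNHNH2 (1.0 equiv), 1,4-dioxane, 50 °C; then 6, K2CO3, 110 °C
Reagents that add atoms: 4-(benzyloxy)-3-methoxyphenylboronic acid 6, COc1cc(B(O)O)ccc1OCc1ccccc1
Why: Barluenga–Valdés reductive coupling, in which one equivalent of tosylhydrazide condenses with the aldehyde far faster than with the hindered, donor-substituted ketone, base-induced loss of sulfinate (Bamford–Stevens) gives diazoalkane 8, its carbon adds to the boron of 6, the electron-rich aryl group shifts from boron to carbon with loss of nitrogen, and the doubly benzylic boronic acid 9 protodeboronates in the basic medium.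

**Step 4**
Reactants: 10 6-[4-(benzyloxy)-3-methoxybenzyl]-7-[(4-methoxybenzyl)oxy]indan-1-one
Product: 11 (E)-6-[4-(benzyloxy)-3-methoxybenzyl]-2-[(dimethylamino)methylidene]-7-[(4-methoxybenzyl)oxy]indan-1-one
Conditions: t-BuOCH(NMe2)2, toluene, 100 °C
Reagents that add atoms: Bredereck's reagent (tert-butoxybis(dimethylamino)methane), CC(C)(C)OC(N(C)C)N(C)C
Why: condensation of the only acidic CH2 (C2, alpha to the ketone) with Bredereck's reagent gives the vinylogous amide, a standard reaction of indan-1-ones that needs no added acid or base and touches neither the ethers nor the diarylmethane.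

**Step 5**
Reactants: 11 (E)-6-[4-(benzyloxy)-3-methoxybenzyl]-2-[(dimethylamino)methylidene]-7-[(4-methoxybenzyl)oxy]indan-1-one
Product: 12 6-[4-(benzyloxy)-3-methoxybenzyl]-7-[(4-methoxybenzyl)oxy]indane-1,2-dione
Conditions: O2, visible light, tetraphenylporphyrin (cat.), CH2Cl2, −78 °C to rt
Reagents that add atoms: oxygen, O=O
Why: enaminone photooxygenation, in which singlet oxygen adds [2+2] to the electron-rich C=C bond and the dioxetane splits into the 1,2-dione and dimethylformamide, a neutral entry to the dione that avoids the strong acid and formaldehyde of an oximino ketone hydrolysis (chloromethylation of the dialkoxyarene, loss of the 4-methoxybenzyl ether) and cannot cleave the dione further.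

**Step 6**
Reactants: 12 6-[4-(benzyloxy)-3-methoxybenzyl]-7-[(4-methoxybenzyl)oxy]indane-1,2-dione
Product: 13 6-[4-(benzyloxy)-3-methoxybenzyl]-2,2-dimethoxy-7-[(4-methoxybenzyl)oxy]indan-1-one
Conditions: HC(OMe)3, TsOH·H2O (cat.), MeOH, 40 °C; Et3N quench
Reagents that add atoms: trimethyl orthoformate, COC(OC)OC
Why: acid-catalysed ketalisation with orthoformate as water scavenger goes to C2, the non-conjugated and more electrophilic carbonyl, whereas C1 is deactivated by the ortho ether oxygen and shielded in the peri position; loss of methanol from the ketal is no threat at this stage because it would create a 2-methoxyindenone.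

**Step 7**
Reactants: 13 6-[4-(benzyloxy)-3-methoxybenzyl]-2,2-dimethoxy-7-[(4-methoxybenzyl)oxy]indan-1-one
Product: 14 (Z)-6-[4-(benzyloxy)-3-methoxybenzyl]-2,2-dimethoxy-7-[(4-methoxybenzyl)oxy]indan-1-one oxime (hydroxyl on the C2 side, anti to C7a)
Conditions: NH2OH·HCl, pyridine, EtOH, 80 °C
Reagents that add atoms: hydroxylamine hydrochloride, NO.Cl
Why: oxime formation at the remaining ketone, which two alpha oxygens make more electrophilic, under pyridine buffering that leaves the ketal intact; the conditions allow E/Z equilibration and the Z isomer should prevail because the other isomer would press the hydroxyl oxygen against the in-plane C7 ether oxygen, any minor isomer being separated by chromatography and re-equilibrated.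

**Step 8**
Reactants: 14 (Z)-6-[4-(benzyloxy)-3-methoxybenzyl]-2,2-dimethoxy-7-[(4-methoxybenzyl)oxy]indan-1-one oxime
Product: 16 7-[4-(benzyloxy)-3-methoxybenzyl]-3,3-dimethoxy-8-[(4-methoxybenzyl)oxy]-3,4-dihydroquinolin-2(1H)-one, via oxime mesylate 15 (not isolated)
Conditions: MsCl, Et3N, CH2Cl2, −20 °C; cold aqueous wash, solvent exchange; (CF3)2CHOH–H2O 9:1, 2,6-lutidine, 45 °C
Reagents that add atoms: water, O
Why: Mesylation at low temperature fixes the Z geometry, and in the strongly ionising, buffered fluoroalcohol the N–O bond ionises in concert with a 1,2-shift of the antiperiplanar C7a from C1 to nitrogen; water adds to the cyclic nitrilium (imidoyl) species and tautomerisation gives lactam 16, in which old C1 is C2, the ketal carbon is C3 and the benzylic CH2 is C4. The closest known reaction is the Beckmann rearrangement of indan-1-one oxime sulfonates to 3,4-dihydroquinolin-2(1H)-ones by aryl migration. The six-membered lactam arises by one-atom ring expansion of the five-membered ring (nitrogen inserted into C1–C7a), not by a cyclisation, and N1–C8a is the only new skeletal bond. No stereocentre is formed. The selectivity needed is aryl migration over Beckmann fragmentation at the cation-stabilising ketal carbon, and it depends only on which group lies anti to the leaving group: the in-plane C7 ether oxygen, peri to C1, keeps the oxime oxygen on the C2 side, where it fits between the two out-of-plane methoxy groups. The quaternary C2 also excludes Neber and ene-hydroxylamine side paths, and the lutidine buffer keeps acid from isomerising the sulfonate or opening the ketal.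

**Step 9**
Reactants: 16 7-[4-(benzyloxy)-3-methoxybenzyl]-3,3-dimethoxy-8-[(4-methoxybenzyl)oxy]-3,4-dihydroquinolin-2(1H)-one
Product: 17 7-[4-(benzyloxy)-3-methoxybenzyl]-8-hydroxy-3-methoxyquinolin-2(1H)-one
Conditions: CF3CO2H–CH2Cl2 1:3 (anhydrous), anisole, 0 °C to 35 °C
Reagents that add atoms: none
Why: anhydrous Brønsted acid performs two known reactions at once, the SN1 cleavage of the 4-methoxybenzyl aryl ether (cation taken up by anisole) and the ketal-to-enol-ether loss of methanol known from the cracking of pyruvate ketals to 2-alkoxyacrylates, here driven by formation of the aromatic 2-quinolone ring, while the unsubstituted benzyl ether ionises far more slowly and should stay.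

**Step 10**
Reactants: 17 7-[4-(benzyloxy)-3-methoxybenzyl]-8-hydroxy-3-methoxyquinolin-2(1H)-one
Product: 18 sodium 7-[4-(benzyloxy)-3-methoxybenzyl]-3-methoxy-2-oxo-1,2-dihydroquinolin-8-yl sulfate
Conditions: SO3·pyridine, pyridine, 50 °C; aq. NaHCO3; C18 chromatography
Reagents that add atoms: sulfur trioxide–pyridine complex, O=S(=O)([O-])[n+]1ccccc1; sodium hydrogen carbonate, [Na+].OC([O-])=O
Why: O-sulfation of a phenol with sulfur trioxide–pyridine, in which C8–OH is the only free hydroxyl, any transient sulfation of the lactam is undone in the bicarbonate work-up, and isolation as the sodium salt protects the acid-labile ester.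

**Step 11**
Reactants: 18 sodium 7-[4-(benzyloxy)-3-methoxybenzyl]-3-methoxy-2-oxo-1,2-dihydroquinolin-8-yl sulfate
Product: 20 scolopendrine (7-(4-hydroxy-3-methoxybenzyl)-3-methoxy-2-oxo-1,2-dihydroquinolin-8-yl hydrogen sulfate), via sodium salt 19 (not isolated)
Conditions: H2 (1 atm), 10% Pd/C, MeOH, rt; filter; aq. HCl (1.0 equiv), 0 °C; C18 desalting, lyophilisation
Reagents that add atoms: none
Why: hydrogenolysis of the benzyl aryl ether over palladium under neutral conditions leaves aryl sulfate salts, the 2-quinolone ring and the diarylmethane untouched, and one equivalent of cold acid followed by rapid desalting liberates the hydrogen sulfate.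

**Compound list**
1 | 7-hydroxyindan-1-one | O=C1CCc2cccc(O)c21 | starting material
2 | paraformaldehyde (as formaldehyde) | C=O | starting material
3 | 7-hydroxy-1-oxo-2,3-dihydro-1H-indene-6-carbaldehyde | O=Cc1ccc2CCC(=O)c2c1O | intermediate
4 | 4-methoxybenzyl chloride | COc1ccc(CCl)cc1 | starting material
5 | 7-[(4-methoxybenzyl)oxy]-1-oxo-2,3-dihydro-1H-indene-6-carbaldehyde | O=Cc1ccc2CCC(=O)c2c1OCc1ccc(OC)cc1 | intermediate
6 | 4-(benzyloxy)-3-methoxyphenylboronic acid | COc1cc(B(O)O)ccc1OCc1ccccc1 | starting material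
7 | (E)-N-tosylhydrazone of the aldehyde group of 5 | Cc1ccc(cc1)S(=O)(=O)N/N=C/c1ccc2CCC(=O)c2c1OCc1ccc(OC)cc1 | intermediate (not isolated)
8 | 6-(diazomethyl)-7-[(4-methoxybenzyl)oxy]indan-1-one | [N-]=[N+]=Cc1ccc2CCC(=O)c2c1OCc1ccc(OC)cc1 | intermediate (not isolated)
9 | {[4-(benzyloxy)-3-methoxyphenyl][7-(4-methoxybenzyloxy)-1-oxoindan-6-yl]methyl}boronic acid (racemic, centre lost in the same flask) | OB(O)C(c1ccc(OCc2ccccc2)c(OC)c1)c1ccc2CCC(=O)c2c1OCc1ccc(OC)cc1 | intermediate (not isolated)
10 | 6-[4-(benzyloxy)-3-methoxybenzyl]-7-[(4-methoxybenzyl)oxy]indan-1-one | COc1cc(Cc2ccc3CCC(=O)c3c2OCc2ccc(OC)cc2)ccc1OCc1ccccc1 | intermediate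
11 | (E)-6-[4-(benzyloxy)-3-methoxybenzyl]-2-[(dimethylamino)methylidene]-7-[(4-methoxybenzyl)oxy]indan-1-one | COc1cc(Cc2ccc3C/C(=C\N(C)C)C(=O)c3c2OCc2ccc(OC)cc2)ccc1OCc1ccccc1 | intermediate
12 | 6-[4-(benzyloxy)-3-methoxybenzyl]-7-[(4-methoxybenzyl)oxy]indane-1,2-dione | COc1cc(Cc2ccc3CC(=O)C(=O)c3c2OCc2ccc(OC)cc2)ccc1OCc1ccccc1 | intermediate
13 | 6-[4-(benzyloxy)-3-methoxybenzyl]-2,2-dimethoxy-7-[(4-methoxybenzyl)oxy]indan-1-one | COc1cc(Cc2ccc3CC(OC)(OC)C(=O)c3c2OCc2ccc(OC)cc2)ccc1OCc1ccccc1 | intermediate
14 | (Z)-6-[4-(benzyloxy)-3-methoxybenzyl]-2,2-dimethoxy-7-[(4-methoxybenzyl)oxy]indan-1-one oxime | O/N=C1\C(OC)(OC)Cc2ccc(Cc3ccc(OCc4ccccc4)c(OC)c3)c(OCc3ccc(OC)cc3)c12 | intermediate (key-step precursor)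
15 | (Z)-O-methanesulfonyl oxime of 13 | CS(=O)(=O)O/N=C1\C(OC)(OC)Cc2ccc(Cc3ccc(OCc4ccccc4)c(OC)c3)c(OCc3ccc(OC)cc3)c12 | intermediate (not isolated)
16 | 7-[4-(benzyloxy)-3-methoxybenzyl]-3,3-dimethoxy-8-[(4-methoxybenzyl)oxy]-3,4-dihydroquinolin-2(1H)-one | COC1(OC)Cc2ccc(Cc3ccc(OCc4ccccc4)c(OC)c3)c(OCc3ccc(OC)cc3)c2NC1=O | intermediate (key-step product)
17 | 7-[4-(benzyloxy)-3-methoxybenzyl]-8-hydroxy-3-methoxyquinolin-2(1H)-one | COc1cc(Cc2ccc3cc(OC)c(=O)[nH]c3c2O)ccc1OCc1ccccc1 | intermediate
18 | sodium 7-[4-(benzyloxy)-3-methoxybenzyl]-3-methoxy-2-oxo-1,2-dihydroquinolin-8-yl sulfate | COc1cc(Cc2ccc3cc(OC)c(=O)[nH]c3c2OS(=O)(=O)[O-])ccc1OCc1ccccc1.[Na+] | intermediate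
19 | sodium 7-(4-hydroxy-3-methoxybenzyl)-3-methoxy-2-oxo-1,2-dihydroquinolin-8-yl sulfate | COc1cc(Cc2ccc3cc(OC)c(=O)[nH]c3c2OS(=O)(=O)[O-])ccc1O.[Na+] | intermediate (not isolated)
20 | scolopendrine | COc1cc(Cc2ccc3cc(OC)c(=O)[nH]c3c2OS(=O)(=O)O)ccc1O | target

**Total step count:** 11. **Longest linear sequence:** 11 steps, from 1.

**Steps most likely to fail**

**Step 8 (ring expansion).**
- Ionisation of a minor or isomerised sulfonate in which the ketal carbon lies anti would cleave the C1–C2 bond instead of shifting the aryl carbon.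
- The ring-locked, coplanar aryl group gets little π assistance and the two alpha oxygens retard ionisation, so the mesylate may merely be hydrolysed back to the oxime.
- Slow or unselective oximation in step 7 would have the same effect.

Fallback: nitrogen is inserted before C2 is oxidised, setting out from 10 and returning at 17.
- Oximation (NH2OH·HCl, NaOAc, EtOH) gives (E)-6-[4-(benzyloxy)-3-methoxybenzyl]-7-[(4-methoxybenzyl)oxy]indan-1-one oxime F1. Its C2 is a plain CH2 that neither crowds the hydroxyl nor supports a cation.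
- Mesylation and the same buffered solvolysis give 7-[4-(benzyloxy)-3-methoxybenzyl]-8-[(4-methoxybenzyl)oxy]-3,4-dihydroquinolin-2(1H)-one F2.
- Boc2O/DMAP gives tert-butyl 7-[4-(benzyloxy)-3-methoxybenzyl]-8-[(4-methoxybenzyl)oxy]-2-oxo-3,4-dihydroquinoline-1(2H)-carboxylate F3. Its C3–H is acidic enough for LiHMDS, so the diarylmethane is not deprotonated.
- Enolate hydroxylation with 2-(phenylsulfonyl)-3-phenyloxaziridine gives the racemic 3-hydroxy derivative of that carbamate F4.
- Dess–Martin oxidation and enolisation give tert-butyl 7-[4-(benzyloxy)-3-methoxybenzyl]-3-hydroxy-8-[(4-methoxybenzyl)oxy]-2-oxoquinoline-1(2H)-carboxylate F5.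
- TMSCHN2 methylates the enolic hydroxyl to the corresponding 3-methoxy carbamate F6.
- CF3CO2H/anisole removes the Boc and 4-methoxybenzyl groups to give 17.

**Step 1 (ortho-formylation).**
- Soft enolisation of the magnesium-chelated ketone by the amine would lead to aldol addition or methylenation with formaldehyde at C2.
- The phenoxide is deactivated by the peri carbonyl group and may attack formaldehyde only sluggishly.

Fallback: a sigmatropic route to the same aldehyde, setting out from 1 and returning at 3.
- Allyl bromide and K2CO3 in acetone give 7-(allyloxy)indan-1-one F7.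
- Aromatic Claisen rearrangement (N,N-diethylaniline, 200 °C) can only reach C6 and gives 6-allyl-7-hydroxyindan-1-one F8.
- Alkene migration with RuHCl(CO)(PPh3)3 gives 7-hydroxy-6-[(E)-prop-1-en-1-yl]indan-1-one F9.
- Lemieux–Johnson cleavage (OsO4 cat., NaIO4) gives 3.

**Step 9 (acid-induced elimination and ether cleavage).**
- Acid strong enough to ionise the ketal, which the neighbouring lactam carbonyl deactivates, may also start to remove the benzyl ether.
- The C3 oxocarbenium ion may be intercepted by adventitious water (hydrolysis instead of elimination) or by the arene scavenger.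
- The liberated 4-methoxybenzyl cation may alkylate the product.

Fallback: the two events are separated and the elimination is made non-protic, setting out from 16 and returning at 17.
- TMSOTf and i-Pr2NEt in CH2Cl2 (the silyl triflate/amine conversion of acetals into enol ethers, here by way of the O-silyl imidate) followed by bicarbonate work-up give 7-[4-(benzyloxy)-3-methoxybenzyl]-3-methoxy-8-[(4-methoxybenzyl)oxy]quinolin-2(1H)-one F10.
- Dilute CF3CO2H with Et3SiH at 0 °C, now free of any reducible ketal, takes off the 4-methoxybenzyl group to give 17.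

**Further compounds**
F1 | step 8 | (E)-6-[4-(benzyloxy)-3-methoxybenzyl]-7-[(4-methoxybenzyl)oxy]indan-1-one oxime | O/N=C1\CCc2ccc(Cc3ccc(OCc4ccccc4)c(OC)c3)c(OCc3ccc(OC)cc3)c12
F2 | step 8 | 7-[4-(benzyloxy)-3-methoxybenzyl]-8-[(4-methoxybenzyl)oxy]-3,4-dihydroquinolin-2(1H)-one | O=C1CCc2ccc(Cc3ccc(OCc4ccccc4)c(OC)c3)c(OCc3ccc(OC)cc3)c2N1
F3 | step 8 | tert-butyl 7-[4-(benzyloxy)-3-methoxybenzyl]-8-[(4-methoxybenzyl)oxy]-2-oxo-3,4-dihydroquinoline-1(2H)-carboxylate | CC(C)(C)OC(=O)N1C(=O)CCc2ccc(Cc3ccc(OCc4ccccc4)c(OC)c3)c(OCc3ccc(OC)cc3)c21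
F4 | step 8 | tert-butyl 7-[4-(benzyloxy)-3-methoxybenzyl]-3-hydroxy-8-[(4-methoxybenzyl)oxy]-2-oxo-3,4-dihydroquinoline-1(2H)-carboxylate (racemic) | CC(C)(C)OC(=O)N1C(=O)C(O)Cc2ccc(Cc3ccc(OCc4ccccc4)c(OC)c3)c(OCc3ccc(OC)cc3)c21
F5 | step 8 | tert-butyl 7-[4-(benzyloxy)-3-methoxybenzyl]-3-hydroxy-8-[(4-methoxybenzyl)oxy]-2-oxoquinoline-1(2H)-carboxylate | CC(C)(C)OC(=O)n1c(=O)c(O)cc2ccc(Cc3ccc(OCc4ccccc4)c(OC)c3)c(OCc3ccc(OC)cc3)c21
F6 | step 8 | tert-butyl 7-[4-(benzyloxy)-3-methoxybenzyl]-3-methoxy-8-[(4-methoxybenzyl)oxy]-2-oxoquinoline-1(2H)-carboxylate | CC(C)(C)OC(=O)n1c(=O)c(OC)cc2ccc(Cc3ccc(OCc4ccccc4)c(OC)c3)c(OCc3ccc(OC)cc3)c21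
F7 | step 1 | 7-(allyloxy)indan-1-one | C=CCOc1cccc2CCC(=O)c12
F8 | step 1 | 6-allyl-7-hydroxyindan-1-one | C=CCc1ccc2CCC(=O)c2c1O
F9 | step 1 | 7-hydroxy-6-[(E)-prop-1-en-1-yl]indan-1-one | C/C=C/c1ccc2CCC(=O)c2c1O
F10 | step 9 | 7-[4-(benzyloxy)-3-methoxybenzyl]-3-methoxy-8-[(4-methoxybenzyl)oxy]quinolin-2(1H)-one | COc1cc(Cc2ccc3cc(OC)c(=O)[nH]c3c2OCc2ccc(OC)cc2)ccc1OCc1ccccc1
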